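**Assumption (one line):** (R)-4-methyloxolan-2-one and ethyl [(tert-butyldimethylsilyl)oxy]acetate are taken as catalogue items; locants C1–C20 in all descriptions follow the briarane numbering of the target (C1 quaternary ring-fusion carbon, C2–C9 ten-membered ring, C10 ring-fusion CH, C11–C14 ring A, C15 methyl on C1, C16 methylidene on C5, C17/C18/C19 lactone CH/methyl/carbonyl, C20 methylidene on C11).

## Retrosynthetic overview

1. Target ⇐ oxidative lactonisation of a macrocyclic 7,19-diol ⇐ ten-membered ring closed last at C6–C7 by an intramolecular chromium-mediated γ-chloroallylation, which installs Cl, C6, C7 and the C5 methylidene together.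
2. Seco precursor ⇐ C8–C9 bond by Mukaiyama aldol of a chiral butyrolactone ketene acetal (C7, C8, C17–C19) with a ring A C9 aldehyde, with C9 then set by oxidation and reduction; C2–C3 bond by addition of a chlorodienylzinc to a C2 aldehyde.
3. Ring A (key step) ⇐ 6-endo radical cyclisation of a tertiary α-lactone radical onto a Z-trisubstituted alkene. This forms C1–C10, the C1 quaternary centre, C10 and the C11 methylidene, with C13 relaying its configuration through a lactone tether.
4. Radical precursor ⇐ (S)-epichlorohydrin + a Z-alkenyl Grignard reagent + propanoic acid.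
5. Ring order: γ-lactone tether → ring A (radical) → ten-membered ring (chromium) → final γ-lactone.

## Route

**Step 1**
Reactants: 1 but-2-yn-1-ol
Product: 3 (2Z)-3-iodobut-2-en-1-ol, via cyclic alkenylalanate 2 (not isolated)
Conditions: NaAlH2(OCH2CH2OMe)2, Et2O, 0 °C to rt; then I2, THF, −78 °C
Reagents that add atoms: iodine, II
Why: Hydroxyl-directed trans-hydroalumination places aluminium on C3 inside a five-membered alanate, cis to CH2O, and iodinolysis with retention gives the Z iodide (Corey-type hydroalumination–iodination).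

**Step 2**
Reactants: 3 (2Z)-3-iodobut-2-en-1-ol
Product: 4 triethyl{[(2Z)-3-iodobut-2-en-1-yl]oxy}silane
Conditions: Et3SiCl, imidazole, CH2Cl2, 0 °C
Reagents that add atoms: chlorotriethylsilane, CC[Si](Cl)(CC)CC
Why: Standard silylation; the primary triethylsilyl ether is chosen because it can later be oxidised directly to the aldehyde.

**Step 3**
Reactants: 4 triethyl{[(2Z)-3-iodobut-2-en-1-yl]oxy}silane; 5 (S)-epichlorohydrin
Product: 8 (2S)-2-{(2Z)-2-methyl-4-[(triethylsilyl)oxy]but-2-en-1-yl}oxirane, via alkenylmagnesium chloride 6 (not isolated), via chlorohydrin 7 (not isolated)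
Conditions: i-PrMgCl·LiCl, THF, −20 °C; CuI (10 mol%), 5, −40 to 0 °C; then 2 M NaOH, rt
Reagents that add atoms: none
Why: Iodine–magnesium exchange keeps the Z geometry, copper-catalysed SN2 opening occurs at the epoxide CH2, and the alkoxide then displaces chloride; the C13 stereocentre is carried over untouched from epichlorohydrin.

**Step 4**
Reactants: 8 (2S)-2-{(2Z)-2-methyl-4-[(triethylsilyl)oxy]but-2-en-1-yl}oxirane; 9 propanoic acid
Product: 11 (5R)-3-methyl-5-{(2Z)-2-methyl-4-[(triethylsilyl)oxy]but-2-en-1-yl}oxolan-2-one (both C3 epimers), via hydroxy acid 10 (not isolated)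
Conditions: 9, LiN(i-Pr)2 (2.2 equiv), THF/DMPU, 0 °C; 8, 45 °C; then AcOH; PhMe, 60 °C
Reagents that add atoms: none
Why: Creger-type opening of the terminal epoxide by the propanoate dianion followed by γ-lactonisation; the α-methyl epimers are irrelevant because this carbon becomes a radical.

**Step 5**
Reactants: 11 lactone (both C3 epimers)
Product: 12 (5S)-3-bromo-3-methyl-5-{(2Z)-2-methyl-4-[(triethylsilyl)oxy]but-2-en-1-yl}oxolan-2-one (both C3 epimers)
Conditions: LiN(i-Pr)2, THF, −78 °C; BrCCl2CCl2Br, −78 °C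
Reagents that add atoms: 1,2-dibromotetrachloroethane, BrC(Cl)(Cl)C(Cl)(Cl)Br
Why: Electrophilic bromination of the lactone enolate gives the tertiary α-bromo lactone, the same structural type as an atom-transfer initiator.

**Step 6 (key step)**
Reactants: 12 α-bromo lactone
Product: 14 (1S,2S,5S)-1-methyl-3-methylidene-2-{[(triethylsilyl)oxy]methyl}-6-oxabicyclo[3.2.1]octan-7-one, via tertiary bromide 13 (not isolated)
Conditions: CuBr (30 mol%), tris(2-pyridylmethyl)amine (30 mol%), PhMe, 110 °C, 0.01 M; then DBU, 80 °C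
Reagents that add atoms: none
Why: Proposed new method: monovalent copper abstracts bromine reversibly to give the tertiary α-lactone radical at C1, which therefore survives long enough for a 6-endo-trig attack on the less substituted terminus (C10) of the electron-rich Z-trisubstituted alkene (5-exo would give a strained 2-oxabicyclo[2.2.1]heptanone); the lactone tether forces the C1–C10 bond onto the face of the C13 side chain so C1 follows from C13, the chair transition state of the Z-alkene places CH2OSiEt3 axial and anti to the lactone bridge so C10 is set, bromine transfer to the C11 radical from the open exo face gives the equatorial bromide 13, and anti-elimination with DBU can then only use the methyl hydrogens, giving the exocyclic methylene; the closest known reactions are copper-catalysed atom-transfer radical cyclisations of α-bromo esters and the 6-endo cyclisations of α-carbonyl radicals in Mn(OAc)3 chemistry.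

**Step 7**
Reactants: 14 bridged lactone
Product: 15 (1S,2S,5S)-5-hydroxy-1-methyl-3-methylidene-2-{[(triethylsilyl)oxy]methyl}cyclohexane-1-carbaldehyde
Conditions: i-Bu2AlH (1.2 equiv), CH2Cl2, −78 °C; aqueous potassium sodium tartrate
Reagents that add atoms: none
Why: Half-reduction of the lactone; the bridged lactol opens to the all-equatorial hydroxy aldehyde, which unmasks C2 as a neopentyl, non-enolisable aldehyde.

**Step 8**
Reactants: 16 ethyl [(tert-butyldimethylsilyl)oxy]acetate; 17 ethynyltrimethylsilane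
Product: 19 1-[(tert-butyldimethylsilyl)oxy]-4-(trimethylsilyl)but-3-yn-2-one, via lithium acetylide 18 (not isolated)
Conditions: 17, n-BuLi, THF, −78 °C; BF3·OEt2; 16, −78 °C
Reagents that add atoms: none
Why: Boron trifluoride-promoted addition of a lithium acetylide to an ester stops at the ynone (Yamaguchi–Hirao alkynylation).

**Step 9**
Reactants: 19 ynone
Product: 20 (E)-tert-butyl{[2-(chloromethylidene)-4-(trimethylsilyl)but-3-yn-1-yl]oxy}dimethylsilane
Conditions: ClCH2PPh3Cl, NaN(SiMe3)2, THF, −78 °C to rt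
Reagents that add atoms: (chloromethyl)triphenylphosphonium chloride, [Cl-].ClC[P+](c1ccccc1)(c1ccccc1)c1ccccc1
Why: Wittig chloromethylenation places chlorine syn to the slim alkynyl group (E major); the minor Z isomer need not be removed because both give the same allylchromium species in step 22.

**Step 10**
Reactants: 20 silylated chloroenyne
Product: 21 (E)-tert-butyl{[2-(chloromethylidene)but-3-yn-1-yl]oxy}dimethylsilane
Conditions: K2CO3 (cat.), MeOH, 0 °C
Reagents that add atoms: none
Why: Selective methanolysis of the alkynyl C–Si bond; the silyl ether and vinyl chloride are untouched.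

**Step 11**
Reactants: 15 hydroxy aldehyde; 21 chloroenyne
Product: 24 C2 carbinol, (2E,4E)-1-[(1S,2S,5S)-5-hydroxy-1-methyl-3-methylidene-2-{[(triethylsilyl)oxy]methyl}cyclohexyl]-5-[(tert-butyldimethylsilyl)oxy]-4-(chloromethylidene)pent-2-en-1-ol with C2 as in the target, via dienylzirconocene chloride 22 (not isolated), via dienyl(methyl)zinc 23 (not isolated)
Conditions: 21, Cp2Zr(H)Cl, CH2Cl2, rt; Me2Zn, PhMe, −65 °C; 15, 0 °C
Reagents that add atoms: none
Why: Syn hydrozirconation of the terminal alkyne fixes the E C3=C4 bond, zirconium-to-zinc exchange gives a mild alkenylzinc (Wipf alkenylation), and Felkin–Anh addition anti to the C10 branch of the quaternary α-carbon (CH2 inside, methyl outside) sets C2 as S.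

**Step 12**
Reactants: 24 diol
Product: 25 C2,C13 diacetate
Conditions: Ac2O, pyridine, DMAP (cat.), CH2Cl2, rt
Reagents that add atoms: acetic anhydride, CC(=O)OC(C)=O
Why: Acetylation of both secondary alcohols installs two of the three final acetates and blocks the C2 hydroxyl from forming a lactol with the C9 aldehyde made next.

**Step 13**
Reactants: 25 diacetate
Product: 26 C9 aldehyde
Conditions: (COCl)2, DMSO, CH2Cl2, −78 to −30 °C; Et3N, −78 °C
Reagents that add atoms: none
Why: Swern conditions cleave and oxidise a primary triethylsilyl ether in one operation while the tert-butyldimethylsilyl ether survives (oxidative desilylation); the epimerisable β,γ-unsaturated aldehyde is used at once.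

**Step 14**
Reactants: 27 (R)-4-methyloxolan-2-one
Product: 28 (3R,4S)-3-hydroxy-4-methyloxolan-2-one
Conditions: KN(SiMe3)2, THF, −78 °C; 3-phenyl-2-(phenylsulfonyl)oxaziridine, −78 °C
Reagents that add atoms: 3-phenyl-2-(phenylsulfonyl)oxaziridine, O=S(=O)(N1OC1c1ccccc1)c1ccccc1
Why: Davis hydroxylation of the lactone enolate occurs anti to the β-methyl group; this centre is re-formed in step 15, and C17 comes from the starting lactone.

**Step 15**
Reactants: 26 C9 aldehyde; 28 hydroxy lactone
Product: 31 aldol diol (C8 as in the target, both C9 epimers), via bis(trimethylsilyl) ketene acetal 29 (not isolated), via bis(trimethylsilyl) aldol adduct 30 (not isolated)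
Conditions: 28, LiN(i-Pr)2 (2.2 equiv), Me3SiCl, THF, −78 °C to rt; then 26, Sc(OTf)3 (10 mol%), CH2Cl2, −78 °C; citric acid, MeOH, 0 °C
Reagents that add atoms: none
Why: Non-basic Mukaiyama aldol of a tetrasubstituted ketene acetal forms C8–C9; the aldehyde attacks the face anti to the C17 methyl, which sets the C8 quaternary carbinol, and the C9 mixture is converged in the next two steps.

**Step 16**
Reactants: 31 aldol diol
Product: 32 C9 ketone
Conditions: Dess–Martin periodinane, NaHCO3, CH2Cl2, 0 °C
Reagents that add atoms: none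
Why: Neutral oxidation of the secondary alcohol in the presence of the tertiary one converges both C9 epimers to a single ketone.

**Step 17**
Reactants: 32 C9 ketone
Product: 33 (9S) alcohol
Conditions: Zn(BH4)2, Et2O, −30 °C
Reagents that add atoms: none
Why: Hydride adds to the zinc chelate of the α-hydroxy ketone anti to the quaternary C1 branch of C10 (Felkin–Anh), which gives the configuration that carbon nucleophiles cannot reach directly; lactone and acetates are inert to this reagent.

**Step 18**
Reactants: 33 diol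
Product: 34 C2,C9,C13 triacetate
Conditions: Ac2O, pyridine, DMAP (cat.), CH2Cl2, 0 °C
Reagents that add atoms: acetic anhydride, CC(=O)OC(C)=O
Why: The secondary C9 alcohol is acetylated while the hindered tertiary C8 alcohol stays free; this is the last acetate and it prevents C9 from competing in the final lactonisation.

**Step 19**
Reactants: 34 triacetate
Product: 35 C16 allylic alcohol
Conditions: HF·pyridine, pyridine, THF, 0 °C
Reagents that add atoms: none
Why: Buffered fluoride removes the primary allylic silyl ether without touching acetates or the lactone.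

**Step 20**
Reactants: 35 allylic alcohol
Product: 36 C16 allylic chloride
Conditions: N-chlorosuccinimide, Me2S, CH2Cl2, −20 to 0 °C
Reagents that add atoms: N-chlorosuccinimide, ClN1C(=O)CCC1=O
Why: Corey–Kim chlorination converts primary allylic alcohols to chlorides by SN2 without allylic transposition and leaves the tertiary alcohol alone.

**Step 21**
Reactants: 36 lactone
Product: 37 C7 lactol (anomer mixture)
Conditions: NaBH4, THF/H2O, AcOH/NaOAc buffer (pH 5), 0 °C
Reagents that add atoms: none
Why: An α-hydroxy γ-lactone is activated enough for buffered borohydride half-reduction, as in the aldonolactone-to-aldose reduction; acetates and the allylic chloride are inert under these conditions and the quaternary α-carbon keeps the lactol closed against over-reduction.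

**Step 22**
Reactants: 37 lactol
Product: 39 macrocyclic 7,19-diol, via allylchromium dichloride 38 (not isolated)
Conditions: CrCl2 (10 equiv), LiI (cat.), THF/DMF, 25 °C, 0.002 M, slow addition
Reagents that add atoms: none
Why: Proposed new method: divalent chromium converts the allylic chloride into the γ-chloroallylchromium species 38, which adds through its γ-carbon (C6) to the aldehyde released from the lactol in a chair transition state (Takai–Utimoto chloroallylation, a Nozaki–Hiyama allylation known intermolecularly and here used for ten-membered ring closure like the chromium-mediated germacranolide cyclisations), giving the anti chlorohydrin (6S,7R) and the C5 methylidene in one step; Felkin–Anh attack anti to the C8 oxygen with C9 inside sets C7.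

**Step 23**
Reactants: 39 macrocyclic diol
Product: 41 CNP0268873.1, via macrocyclic lactol 40 (not isolated)
Conditions: TEMPO (20 mol%), PhI(OAc)2 (2.5 equiv), CH2Cl2, rt
Reagents that add atoms: none
Why: Oxoammonium oxidation is selective for the primary C19 alcohol; the aldehyde is trapped by the C7 hydroxyl (C9 is acetylated, C8 is tertiary) and the lactol is oxidised on to the γ-lactone (oxidative lactonisation of a 1,4-diol), so C17 is not exposed to base.

## Compound list

1 | but-2-yn-1-ol | CC#CCO | starting material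
2 | sodium cyclic alkenylalanate (2,2-bis(2-methoxyethoxy)-3-methyl-2,5-dihydro-1,2-oxaluminol-2-uide) | CC1=CCO[Al-]1(OCCOC)OCCOC.[Na+] | intermediate
3 | (2Z)-3-iodobut-2-en-1-ol | C/C(I)=C/CO | intermediate
4 | triethyl{[(2Z)-3-iodobut-2-en-1-yl]oxy}silane | C/C(I)=C/CO[Si](CC)(CC)CC | intermediate
5 | (S)-epichlorohydrin | ClC[C@@H]1CO1 | starting material
6 | chloro{(2Z)-4-[(triethylsilyl)oxy]but-2-en-2-yl}magnesium | C/C([Mg]Cl)=C/CO[Si](CC)(CC)CC | intermediate
7 | (2S,4Z)-1-chloro-4-methyl-6-[(triethylsilyl)oxy]hex-4-en-2-ol | CC[Si](CC)(CC)OC/C=C(C)\C[C@H](O)CCl | intermediate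
8 | (2S)-2-{(2Z)-2-methyl-4-[(triethylsilyl)oxy]but-2-en-1-yl}oxirane | CC[Si](CC)(CC)OC/C=C(C)\C[C@H]1CO1 | intermediate
9 | propanoic acid | CCC(=O)O | starting material
10 | (4R,6Z)-4-hydroxy-2,6-dimethyl-8-[(triethylsilyl)oxy]oct-6-enoic acid (both C2 epimers) | CC(C(=O)O)C[C@@H](O)C/C(C)=C\CO[Si](CC)(CC)CC | intermediate
11 | (5R)-3-methyl-5-{(2Z)-2-methyl-4-[(triethylsilyl)oxy]but-2-en-1-yl}oxolan-2-one (both C3 epimers) | CC1C[C@H](C/C(C)=C\CO[Si](CC)(CC)CC)OC1=O | intermediate
12 | (5S)-3-bromo-3-methyl-5-{(2Z)-2-methyl-4-[(triethylsilyl)oxy]but-2-en-1-yl}oxolan-2-one (both C3 epimers) | CC1(Br)C[C@H](C/C(C)=C\CO[Si](CC)(CC)CC)OC1=O | intermediate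
13 | 3-bromo-1,3-dimethyl-2-{[(triethylsilyl)oxy]methyl}-6-oxabicyclo[3.2.1]octan-7-one (C1, C10, C13 as in the target; bromine mainly exo) | CC1(Br)C[C@H]2C[C@](C)(C(=O)O2)[C@H]1CO[Si](CC)(CC)CC | intermediate
14 | (1S,2S,5S)-1-methyl-3-methylidene-2-{[(triethylsilyl)oxy]methyl}-6-oxabicyclo[3.2.1]octan-7-one | C=C1C[C@H]2C[C@](C)(C(=O)O2)[C@H]1CO[Si](CC)(CC)CC | intermediate
15 | (1S,2S,5S)-5-hydroxy-1-methyl-3-methylidene-2-{[(triethylsilyl)oxy]methyl}cyclohexane-1-carbaldehyde | C=C1C[C@H](O)C[C@](C)(C=O)[C@H]1CO[Si](CC)(CC)CC | intermediate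
16 | ethyl [(tert-butyldimethylsilyl)oxy]acetate | CCOC(=O)CO[Si](C)(C)C(C)(C)C | starting material
17 | ethynyltrimethylsilane | C#C[Si](C)(C)C | starting material
18 | lithium (trimethylsilyl)acetylide | [Li]C#C[Si](C)(C)C | intermediate
19 | 1-[(tert-butyldimethylsilyl)oxy]-4-(trimethylsilyl)but-3-yn-2-one | C[Si](C)(C)C#CC(=O)CO[Si](C)(C)C(C)(C)C | intermediate
20 | (E)-tert-butyl{[2-(chloromethylidene)-4-(trimethylsilyl)but-3-yn-1-yl]oxy}dimethylsilane (E drawn; minor Z carried along) | C[Si](C)(C)C#C/C(=C\Cl)CO[Si](C)(C)C(C)(C)C | intermediate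
21 | (E)-tert-butyl{[2-(chloromethylidene)but-3-yn-1-yl]oxy}dimethylsilane | C#C/C(=C\Cl)CO[Si](C)(C)C(C)(C)C | intermediate
22 | chloro{(1E,3E)-4-chloro-3-({[tert-butyl(dimethyl)silyl]oxy}methyl)buta-1,3-dien-1-yl}zirconocene | Cl[Zr](/C=C/C(=C\Cl)CO[Si](C)(C)C(C)(C)C)(C1C=CC=C1)C1C=CC=C1 | intermediate
23 | {(1E,3E)-4-chloro-3-({[tert-butyl(dimethyl)silyl]oxy}methyl)buta-1,3-dien-1-yl}(methyl)zinc | C[Zn]/C=C/C(=C\Cl)CO[Si](C)(C)C(C)(C)C | intermediate
24 | C2 carbinol: ring A (13-OH, 9-OSiEt3) carrying at C1 the (2S)-CH(OH)–CH=CH–C(=CHCl)–CH2OSi(t-Bu)Me2 chain, 3E, chloromethylidene E; C1, C2, C10, C13 as in the target | C=C1C[C@H](O)C[C@](C)([C@@H](O)/C=C/C(=C\Cl)CO[Si](C)(C)C(C)(C)C)[C@H]1CO[Si](CC)(CC)CC | intermediate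
25 | 2,13-diacetate of 24 | C=C1C[C@H](OC(C)=O)C[C@](C)([C@@H](OC(C)=O)/C=C/C(=C\Cl)CO[Si](C)(C)C(C)(C)C)[C@H]1CO[Si](CC)(CC)CC | intermediate
26 | C9 aldehyde (2,13-diacetate, 16-OSi(t-Bu)Me2) | C=C1C[C@H](OC(C)=O)C[C@](C)([C@@H](OC(C)=O)/C=C/C(=C\Cl)CO[Si](C)(C)C(C)(C)C)[C@H]1C=O | intermediate
27 | (R)-4-methyloxolan-2-one | O=C1OC[C@H](C)C1 | starting material
28 | (3R,4S)-3-hydroxy-4-methyloxolan-2-one | O=C1OC[C@H](C)[C@H]1O | intermediate
29 | (S)-4-methyl-2,3-bis[(trimethylsilyl)oxy]-4,5-dihydrofuran | C[C@H]1COC(O[Si](C)(C)C)=C1O[Si](C)(C)C | intermediate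
30 | 8,9-bis(trimethylsilyl) ether of 31 (both C9 epimers) | O=C1OC[C@H](C)[C@@]1(O[Si](C)(C)C)C(O[Si](C)(C)C)[C@H]2C(=C)C[C@H](OC(C)=O)C[C@]2(C)[C@@H](OC(C)=O)/C=C/C(=C\Cl)CO[Si](C)(C)C(C)(C)C | intermediate
31 | aldol diol: 3-hydroxy-4-methyloxolan-2-one joined at its C3 (= C8) to C9H(OH) of the ring A fragment; C8, C17 as in the target, both C9 epimers | O=C1OC[C@H](C)[C@@]1(O)C(O)[C@H]2C(=C)C[C@H](OC(C)=O)C[C@]2(C)[C@@H](OC(C)=O)/C=C/C(=C\Cl)CO[Si](C)(C)C(C)(C)C | intermediate
32 | C9 ketone | O=C1OC[C@H](C)[C@@]1(O)C(=O)[C@H]2C(=C)C[C@H](OC(C)=O)C[C@]2(C)[C@@H](OC(C)=O)/C=C/C(=C\Cl)CO[Si](C)(C)C(C)(C)C | intermediate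
33 | (9S) alcohol, 8,9-diol | O=C1OC[C@H](C)[C@@]1(O)[C@@H](O)[C@H]2C(=C)C[C@H](OC(C)=O)C[C@]2(C)[C@@H](OC(C)=O)/C=C/C(=C\Cl)CO[Si](C)(C)C(C)(C)C | intermediate
34 | 2,9,13-triacetate, 8-OH free, 16-OSi(t-Bu)Me2 | O=C1OC[C@H](C)[C@@]1(O)[C@@H](OC(C)=O)[C@H]2C(=C)C[C@H](OC(C)=O)C[C@]2(C)[C@@H](OC(C)=O)/C=C/C(=C\Cl)CO[Si](C)(C)C(C)(C)C | intermediate
35 | C16 allylic alcohol | O=C1OC[C@H](C)[C@@]1(O)[C@@H](OC(C)=O)[C@H]2C(=C)C[C@H](OC(C)=O)C[C@]2(C)[C@@H](OC(C)=O)/C=C/C(=C\Cl)CO | intermediate
36 | C16 allylic chloride (C7 lactone) | O=C1OC[C@H](C)[C@@]1(O)[C@@H](OC(C)=O)[C@H]2C(=C)C[C@H](OC(C)=O)C[C@]2(C)[C@@H](OC(C)=O)/C=C/C(=C\Cl)CCl | intermediate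
37 | C7 lactol of 36 (anomer mixture) | OC1OC[C@H](C)[C@@]1(O)[C@@H](OC(C)=O)[C@H]2C(=C)C[C@H](OC(C)=O)C[C@]2(C)[C@@H](OC(C)=O)/C=C/C(=C\Cl)CCl | intermediate
38 | γ-chloroallylchromium dichloride from 37 | OC1OC[C@H](C)[C@@]1(O)[C@@H](OC(C)=O)[C@H]2C(=C)C[C@H](OC(C)=O)C[C@]2(C)[C@@H](OC(C)=O)/C=C/C(=C\Cl)C[Cr](Cl)Cl | intermediate
39 | macrocyclic 7,19-diol: the target with the lactone opened to 7-OH and 19-CH2OH; all stereocentres as in the target | C=C1C[C@H](OC(C)=O)C[C@]2(C)[C@@H](OC(C)=O)/C=C/C(=C)[C@H](Cl)[C@H](O)[C@@](O)([C@@H](C)CO)[C@@H](OC(C)=O)[C@@H]12 | intermediate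
40 | macrocyclic 7,19-lactol (C19 anomers) | C=C1C[C@H](OC(C)=O)C[C@]2(C)[C@@H](OC(C)=O)/C=C/C(=C)[C@H](Cl)[C@@H]3OC(O)[C@H](C)[C@@]3(O)[C@@H](OC(C)=O)[C@@H]12 | intermediate
41 | CNP0268873.1 | C=C1C[C@H](OC(C)=O)C[C@]2(C)[C@@H](OC(C)=O)/C=C/C(=C)[C@H](Cl)[C@@H]3OC(=O)[C@H](C)[C@@]3(O)[C@@H](OC(C)=O)[C@@H]12 | target

## Count and risks

Total steps: 23. Longest linear sequence: 19 (steps 1–7, 11–13, 15–23).

**Step 6 (radical 6-endo cyclisation).** The risks are premature loss of the C1 radical, a boat transition state giving the C10 epimer, and a mixture of alkene regioisomers. Fallback: change from copper redox catalysis to a degenerative xanthate-transfer chain, setting out from 12 and returning at 14. Bromide 12 is treated with KSC(S)OEt in acetone at 0 °C to give the tertiary S-alkyl xanthate F1 (α-bromoisobutyrate-type substitution). Dilauroyl peroxide, added in portions in refluxing 1,2-dichloroethane, then drives xanthate-transfer cyclisation to the bicyclic tertiary xanthate F2; the dormant xanthate returns the radical repeatedly, which suits a slow cyclisation. Thermolysis of F2 in diphenyl ether at 180 °C gives 14 by syn-elimination towards the methyl group.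

**Step 15 (Mukaiyama aldol forming the C8 quaternary centre on a hindered, epimerisable aldehyde).** Fallback: raise the electrophile to the acyl level, setting out from 26 and returning at 32, which also removes step 16. Pinnick oxidation of 26 (NaClO2, NaH2PO4, 2-methylbut-2-ene, t-BuOH/H2O) gives the carboxylic acid F3. 1-Chloro-N,N,2-trimethylprop-1-en-1-amine in CH2Cl2 converts it into the acid chloride F4. C-Acylation of ketene acetal 29 with F4 (CH2Cl2, −78 to 0 °C) gives the 8-O-trimethylsilyl ketone F5, and citric acid in MeOH releases ketone 32.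

**Step 22 (ten-membered ring closure on a masked aldehyde).** The risks are a lactol that does not open, oligomerisation, and the wrong C6/C7 face. Fallback: replace the aprotic chromium closure of the chloride by an aqueous indium Barbier closure of the bromide, in which the lactol equilibrates freely with the hydroxy aldehyde; it sets out from 35 and returns at 39. Alcohol 35 with CBr4/PPh3 (CH2Cl2, 0 °C) gives the allylic bromide F6. Buffered NaBH4 as in step 21 gives the lactol bromide F7. Indium metal in THF/H2O at high dilution then forms the γ-chloroallylindium species and closes the ring to 39; the anti selectivity is less certain here than with chromium.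

## Further compounds

F1 | step 6 | O-ethyl S-[(5S)-3-methyl-5-{(2Z)-2-methyl-4-[(triethylsilyl)oxy]but-2-en-1-yl}-2-oxooxolan-3-yl] carbonodithioate | CCOC(=S)SC1(C)C[C@H](C/C(C)=C\CO[Si](CC)(CC)CC)OC1=O
F2 | step 6 | O-ethyl S-[1,3-dimethyl-7-oxo-2-{[(triethylsilyl)oxy]methyl}-6-oxabicyclo[3.2.1]octan-3-yl] carbonodithioate | CCOC(=S)SC1(C)C[C@H]2C[C@](C)(C(=O)O2)[C@H]1CO[Si](CC)(CC)CC
F3 | step 15 | C9 carboxylic acid corresponding to aldehyde 26 | C=C1C[C@H](OC(C)=O)C[C@](C)([C@@H](OC(C)=O)/C=C/C(=C\Cl)CO[Si](C)(C)C(C)(C)C)[C@H]1C(=O)O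
F4 | step 15 | C9 acid chloride corresponding to F3 | C=C1C[C@H](OC(C)=O)C[C@](C)([C@@H](OC(C)=O)/C=C/C(=C\Cl)CO[Si](C)(C)C(C)(C)C)[C@H]1C(=O)Cl
F5 | step 15 | 8-O-trimethylsilyl ether of ketone 32 | O=C1OC[C@H](C)[C@@]1(O[Si](C)(C)C)C(=O)[C@H]2C(=C)C[C@H](OC(C)=O)C[C@]2(C)[C@@H](OC(C)=O)/C=C/C(=C\Cl)CO[Si](C)(C)C(C)(C)C
F6 | step 22 | C16 allylic bromide analogue of 36 | O=C1OC[C@H](C)[C@@]1(O)[C@@H](OC(C)=O)[C@H]2C(=C)C[C@H](OC(C)=O)C[C@]2(C)[C@@H](OC(C)=O)/C=C/C(=C\Cl)CBr
F7 | step 22 | C7 lactol of F6 (anomer mixture) | OC1OC[C@H](C)[C@@]1(O)[C@@H](OC(C)=O)[C@H]2C(=C)C[C@H](OC(C)=O)C[C@]2(C)[C@@H](OC(C)=O)/C=C/C(=C\Cl)CBr
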